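The constants of this chemistry are unknown to us, so we fold them into one number read from the runs.

| flask | substrate | partner | free catalyst | remark | time |
|---|---|---|---|---|---|
| Thursday's | 20 mM | 1.05 equiv | 0.56 mol% | run made earlier |  |
| Tuesday's | 13 mM | 1.05 equiv | 0.56 mol% | run made earlier |  |
| Wednesday's | 30 mM | 1.05 equiv | 0.56 mol% | run made earlier |  |
| Saturday's | 20 mM | 1.05 equiv | 0.84 mol% | run made earlier |  |
| ochre | 20 mM | 1.05 equiv (fed, over 1.5 min) | 0.56 mol% | all else is in the flask from the start; the feed brings no volume worth counting | 2.5 min |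
| grey | 20 mM (fed, over 1.5 min) | 1.05 equiv | 0.56 mol% | all else is in the flask from the start; the feed brings no volume worth counting | 2.5 min |
| blue | 20 mM | 1.05 equiv | 0.56 mol% | everything together at the start | 2.5 min |
| red | 20 mM (fed, over 25 s) | 1.05 equiv | 0.56 mol% | all else is in the flask from the start; the feed brings no volume worth counting | 2.5 min |

| run | time / min | target / % | substrate / % |
|---|---|---|---|
| Thursday's | 0.200 | 13.8 | 85.5 |
| Thursday's | 0.667 | 34.5 | 65.3 |
| Thursday's | 1.33 | 50.8 | 48.4 |
| Thursday's | 2.00 | 60.9 | 38.8 |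
| Thursday's | 2.50 | 66.4 | 33.1 |
| Tuesday's | 0.667 | 25.4 | 74.2 |
| Tuesday's | 1.33 | 40.8 | 58.9 |
| Tuesday's | 2.00 | 51.5 | 48.1 |
| Tuesday's | 2.50 | 57.4 | 42.3 |
| Tuesday's | 3.00 | 61.7 | 37.9 |
| Wednesday's | 0.250 | 20.2 | 79.1 |
| Wednesday's | 0.417 | 30.0 | 69.1 |
| Wednesday's | 0.833 | 44.6 | 54.1 |
| Wednesday's | 1.50 | 59.4 | 39.6 |
| Wednesday's | 3.00 | 75.5 | 23.5 |
| Saturday's | 0.250 | 22.9 | 77.3 |
| Saturday's | 0.833 | 47.5 | 51.7 |
| Saturday's | 1.33 | 60.1 | 39.7 |
| Saturday's | 2.00 | 69.2 | 30.1 |
| Saturday's | 3.00 | 78.4 | 21.0 |

(scatter of a reading: 0.3 percentage points)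



* the flask that comes out highest in amount of target, in percent of the substrate charged, or "all alike" when all lie within 1.5 percentage points (ochre / grey / blue / red / all alike)
* target at the end, in percent of the substrate charged, ochre
* target at the end, in percent of the substrate charged, grey
* target at the end, in percent of the substrate charged, blue
* target at the end, in percent of the substrate charged, red

At 1.05 equiv of partner, substrate is the limiting reagent by a small margin. If the rate goes as [substrate][partner], and we take the two concentrations as equal, the balance of substrate integrates to 1/a − 1 = D, where a is the fraction of substrate left and D is the progress number, rate constant times charge times time 2.02, as read from Thursday's run at 2.50 min. So target is D/(1+D). Thursday's D grows steadily, at 0.802 min⁻¹ by 1.33 min and 0.808 min⁻¹ by the end.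

Blue repeats Thursday's recipe, so we expect 66.4% there. A steady feed lasting a time t_f brings its portion late by t_f/2 on average, so for a flask stopped at time t we take D(1 − t_f/(2t)). That gives 1.41 and 58.5% for both grey and ochre, and 1.85 and 64.9% for red.

Was one number enough? It cannot separate grey from ochre. Scaled to blue's charge and time, Tuesday's run gives 2.10 and Wednesday's 1.81, so D does not quite scale with charge.

The forecast names blue, with 59% for ochre, 60% for grey, 66.4% for blue and 65.5% for red, holding that “low early inhibition does not repay the lost concentration”.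

The flasks give 59.7% for ochre, 57.8% for grey, 66.5% for blue and 64.6% for red, so blue stands highest. Read backwards, D is 1.37 for grey and 1.48 for ochre, on either side of our 1.41. Over the first 1.5 min, mean substrate was 6.86 mM in grey and 16.2 mM in ochre.

    substrate + free catalyst ⇌ catalyst intermediate A (K = 52.0 M⁻¹, k = 283 M⁻¹ s⁻¹)
    catalyst intermediate B → by-product + catalyst intermediate C (k = 791 s⁻¹)
    2 catalyst intermediate C ⇌ resting dimer (K = 3100 M⁻¹, k = 10500 M⁻¹ s⁻¹)
    partner + catalyst intermediate A ⇌ catalyst intermediate B (K = 9.26 M⁻¹, k = 680 M⁻¹ s⁻¹)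
    2 catalyst intermediate B → spent catalyst B (k = 435 M⁻¹ s⁻¹)
    free catalyst → spent catalyst A (k = 1.12 × 10⁻⁵ s⁻¹)
    catalyst intermediate C ⇌ free catalyst + target (K = 0.00989 M, k = 14.3 s⁻¹)

In the neighbour of blue with 0.630 equiv of partner, with m that charge, the same balance gives target = m(E − 1)/(E − m), where E = exp((1 − m)D) = 2.11, hence 47.3%. The computed flask gives 52.3% of target, more than our figure.

The readings are calculated for substances that don't exist; the scatter is artificial.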